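**Retrosynthetic overview**

1. Target 40 is a 12,6-germacranolide (ring carbons C1–C10, lactone C11/C12 with exocyclic C13, C14 = CO2Me on C10, C15 = Me on C4). The C9 and C8 esters go on last, onto the macrocyclic 8,9-diol core; the acids come from an Evans aldol and a Sharpless epoxidation.
2. Ten-membered ring (formed second): ring-closing metathesis at C1=C10 between a C1 vinyl group and an acrylate unit placed on C9 by a Morita–Baylis–Hillman reaction.
3. Lactone ring O–C12–C11–C7–C6 (formed first, key step): CO2 is stitched between C11 and C6 of an acyclic α-alkenylboronate/allylic acetate by a Cu/Pd relay. The enabling feature is that C11 is vinylic (it carries the exocyclic C13 methylene) and can be an alkenyl-metal nucleophile for CO2, while C6 is allylic to the C4=C5 olefin, so C4–C5–C6 can become a π-allyl electrophile that the new carboxylate closes onto 5-exo.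
4. Key-step precursor: C5–C6 bond by Nozaki–Hiyama–Kishi coupling of a (Z)-alkenyl iodide (carbocupration of propyne) with an aldehyde whose C7/C8 centres come from a Sharpless epoxy alcohol opened by an alkynylalane; the alkyne becomes the α-alkenylboronate by Markovnikov hydroalumination.

Key step: step 13

Assumption: the Felkin-type diastereomers drawn for steps 11 and 16 are taken as the major products and are separated from their epimers by chromatography; the acetal carbon of 7–9 is drawn as the all-equatorial isomer and disappears in step 8.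

Step 1
Reactants: 1 (E)-but-2-ene-1,4-diol
Product: 2 (E)-4-[(4-methoxybenzyl)oxy]but-2-en-1-ol
Conditions: NaH (1 equiv), PMBCl (1 equiv), Bu4NI (cat.), THF/DMF, 0 °C to rt, diol in excess
Reagents that add atoms: 4-methoxybenzyl chloride, COc1ccc(CCl)cc1
Why: Williamson mono-etherification of a symmetric diol, with excess diol suppressing the bis-ether; no stereocentre is formed.

Step 2
Reactants: 2 (E)-4-[(4-methoxybenzyl)oxy]but-2-en-1-ol
Product: 3 [(2R,3R)-3-{[(4-methoxybenzyl)oxy]methyl}oxiran-2-yl]methanol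
Conditions: Ti(OiPr)4 (10 mol%), D-(−)-diethyl tartrate (12 mol%), t-BuOOH, 4 Å MS, CH2Cl2, −20 °C
Reagents that add atoms: tert-butyl hydroperoxide, CC(C)(C)OO
Why: Sharpless asymmetric epoxidation of an E allylic alcohol; the D-(−)-tartrate catalyst should deliver oxygen to the face that gives the (2R,3R)-epoxy alcohol, fixing the future C8 centre and, before inversion, C7.

Step 3
Reactants: 3 epoxy alcohol
Product: 4 (2S,3S)-3-{[(4-methoxybenzyl)oxy]methyl}-5-(trimethylsilyl)pent-4-yne-1,2-diol
Conditions: TMS-acetylene, n-BuLi, toluene, −78 to 0 °C; Et2AlCl; then 3, 0 °C to rt; Rochelle salt work-up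
Reagents that add atoms: ethynyltrimethylsilane, C#C[Si](C)(C)C
Why: Alkynylalane opening of a 2,3-epoxy alcohol, in which the aluminium alkoxide directs the alkynyl group to C3 of the epoxy alcohol (future C7) with SN2 inversion, so the alkyne ends up anti to the C8 oxygen.

Step 4
Reactants: 4 silylalkyne diol
Product: 5 (2S,3S)-3-{[(4-methoxybenzyl)oxy]methyl}pent-4-yne-1,2-diol
Conditions: K2CO3 (cat.), MeOH, rt
Reagents that add atoms: none
Why: Methanolysis of the alkynyl C–Si bond (protodesilylation) frees the terminal alkyne without touching the stereocentres.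

Step 5
Reactants: 5 alkyne diol
Product: 6 (2S,3S)-1-[(tert-butyldimethylsilyl)oxy]-3-{[(4-methoxybenzyl)oxy]methyl}pent-4-yn-2-ol
Conditions: TBSCl (1.05 equiv), imidazole, CH2Cl2, −20 to 0 °C
Reagents that add atoms: tert-butyldimethylsilyl chloride, CC(C)(C)[Si](C)(C)Cl
Why: Selective silylation of the primary hydroxyl of a 1,2-diol on steric grounds.

Step 6
Reactants: 6 mono-silyl ether
Product: 7 tert-butyl{[(2S,4S,5S)-5-ethynyl-2-(4-methoxyphenyl)-1,3-dioxan-4-yl]methoxy}dimethylsilane
Conditions: DDQ (1.2 equiv), 4 Å MS, CH2Cl2, 0 °C, anhydrous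
Reagents that add atoms: none
Why: DDQ oxidation of the PMB ether to its oxocarbenium ion, trapped by the 1,3-related secondary hydroxyl, should give the six-membered p-methoxybenzylidene acetal (all-equatorial chair), which moves the PMB group towards O8.

Step 7
Reactants: 7 alkynyl acetal
Product: 9 tert-butyl{[(2S,4S,5S)-2-(4-methoxyphenyl)-5-[1-(4,4,5,5-tetramethyl-1,3,2-dioxaborolan-2-yl)ethenyl]-1,3-dioxan-4-yl]methoxy}dimethylsilane, via alkenylalane 8 (not isolated)
Conditions: Ni(dppp)Cl2 (3 mol%), i-Bu2AlH (1.3 equiv), THF, 0 to 22 °C; then MeOBpin (3 equiv), 0 to 22 °C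
Reagents that add atoms: 2-methoxy-4,4,5,5-tetramethyl-1,3,2-dioxaborolane, COB1OC(C)(C)C(C)(C)O1
Why: Nickel-catalysed α-selective (Markovnikov) hydroalumination of a terminal alkyne puts aluminium on the internal carbon (future C11), and Al-to-B exchange with the methoxyboronate gives the 1,1-disubstituted alkenylboronate; no stereocentre is touched.

Step 8
Reactants: 9 alkenylboronate acetal
Product: 10 (2S,3S)-4-[(tert-butyldimethylsilyl)oxy]-3-[(4-methoxybenzyl)oxy]-2-[1-(4,4,5,5-tetramethyl-1,3,2-dioxaborolan-2-yl)ethenyl]butan-1-ol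
Conditions: i-Bu2AlH (3 equiv), CH2Cl2, −78 to 0 °C; Rochelle salt
Reagents that add atoms: none
Why: Regioselective reductive opening of a p-methoxybenzylidene acetal, in which aluminium binds the less hindered primary oxygen, so the PMB ether stays on the secondary O8 and the primary C6 hydroxyl is freed.

Step 9
Reactants: 10 primary alcohol
Product: 11 (2R,3S)-4-[(tert-butyldimethylsilyl)oxy]-3-[(4-methoxybenzyl)oxy]-2-[1-(4,4,5,5-tetramethyl-1,3,2-dioxaborolan-2-yl)ethenyl]butanal
Conditions: Dess–Martin periodinane, NaHCO3, CH2Cl2, 0 °C to rt; used at once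
Reagents that add atoms: none
Why: Buffered Dess–Martin oxidation is non-basic, so the α-stereocentre of the β,γ-unsaturated aldehyde should neither epimerise nor move into conjugation.

Step 10
Reactants: 12 but-3-en-1-ylmagnesium bromide
Product: 15 (1Z)-1-iodo-2-methylhexa-1,5-diene, via but-3-enylcopper 13 (not isolated), via (Z)-alkenylcopper 14 (not isolated)
Conditions: CuBr·SMe2 (1 equiv), Et2O/Me2S, −45 °C; propyne, −25 °C; I2, −45 to 0 °C
Reagents that add atoms: propyne, CC#C; iodine, II
Why: Normant carbocupration adds the butenyl group and copper syn across propyne (alkyl to the internal carbon), and iodinolysis with retention gives the Z trisubstituted alkenyl iodide that carries C1–C5 and C15.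

Step 11
Reactants: 11 aldehyde; 15 (Z)-alkenyl iodide
Product: 17 (2S,3S,4R,5Z)-1-[(tert-butyldimethylsilyl)oxy]-2-[(4-methoxybenzyl)oxy]-6-methyl-3-[1-(4,4,5,5-tetramethyl-1,3,2-dioxaborolan-2-yl)ethenyl]deca-5,9-dien-4-ol, via alkenylchromium(III) dichloride 16 (not isolated)
Conditions: CrCl2 (4 equiv), NiCl2 (2 mol%), DMSO, rt
Reagents that add atoms: none
Why: Nozaki–Hiyama–Kishi coupling adds the alkenylchromium to the aldehyde without base and with retention of the Z geometry (the α-centre and the boronate should survive); the C6 carbinol centre is set by Felkin–Anh attack anti to the C8 branch, reinforced by 1,3-anti induction from the β-OPMB group.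

Step 12
Reactants: 17 allylic alcohol
Product: 18 (2S,3S,4R,5Z)-1-[(tert-butyldimethylsilyl)oxy]-2-[(4-methoxybenzyl)oxy]-6-methyl-3-[1-(4,4,5,5-tetramethyl-1,3,2-dioxaborolan-2-yl)ethenyl]deca-5,9-dien-4-yl acetate
Conditions: Ac2O, pyridine, DMAP (cat.), CH2Cl2, 0 °C
Reagents that add atoms: acetic anhydride, CC(=O)OC(C)=O
Why: Acetylation of the secondary allylic alcohol with retention installs the latent leaving group at C6.

Step 13
Reactants: 18 allylic acetate alkenylboronate
Product: 21 (4S,5R)-4-[(1S)-2-[(tert-butyldimethylsilyl)oxy]-1-[(4-methoxybenzyl)oxy]ethyl]-3-methylidene-5-[(1Z)-2-methylhexa-1,5-dien-1-yl]oxolan-2-one, via potassium alkenylborate 19 (not isolated), via potassium carboxylate 20 (not isolated)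
Conditions: KOtBu (1.05 equiv), THF, 0 °C; then [(IPr)CuCl] (5 mol%), Pd(PPh3)4 (5 mol%), CO2 (1 atm), THF, 65 °C
Reagents that add atoms: carbon dioxide, O=C=O
Why: Proposed new method: a copper/palladium relay in which the tert-butoxide-activated alkenylboronate transmetalates to (IPr)Cu, the alkenylcopper inserts CO2 (C11–C12 bond), and the resulting α-methylene carboxylate attacks C6 of the π-allylpalladium formed by reversible ionisation of the allylic acetate (O–C6 bond); the closest known reactions are the NHC–copper-catalysed carboxylation of alkenylboronic esters with CO2 and the Tsuji–Trost allylic substitution by carboxylates, each established on these bond types but not yet run as one relay. The lactone closes 5-exo onto the π-allyl terminus that bears the tether, with the C4–C5–C6 allyl unit staying outside the ring. No new stereocentre is created: C6 is carried through with net retention (ionisation anti to acetate, carboxylate attack anti to palladium), so the centre set in step 11 and the adjacent C7 centre fix the trans ring fusion. Attack at C6 rather than C4 is secured by ring size (five against seven) and by the full substitution of C4, and the 4Z geometry should hold because syn/anti exchange at C4 would need a tertiary σ-allylpalladium. C-allylation of the alkenylcopper or alkenylboron by the π-allyl is geometrically blocked (it would close a three-membered ring or attack C4), and the CO2 atmosphere turns free alkoxide into carbonate, so the acetate should survive until it is ionised.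

Step 14
Reactants: 21 lactone silyl ether
Product: 22 (4S,5R)-4-[(1S)-2-hydroxy-1-[(4-methoxybenzyl)oxy]ethyl]-3-methylidene-5-[(1Z)-2-methylhexa-1,5-dien-1-yl]oxolan-2-one
Conditions: HF·pyridine, pyridine, THF, 0 °C to rt
Reagents that add atoms: none
Why: Buffered acidic fluoride cleaves the primary TBS ether while sparing the PMB ether, and avoids the basic conditions that would invite translactonisation or conjugate addition to the α-methylene lactone.

Step 15
Reactants: 22 primary alcohol
Product: 23 (2S)-2-[(4-methoxybenzyl)oxy]-2-[(2R,3S)-4-methylidene-2-[(1Z)-2-methylhexa-1,5-dien-1-yl]-5-oxooxolan-3-yl]acetaldehyde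
Conditions: Dess–Martin periodinane, NaHCO3, CH2Cl2, 0 °C to rt; used at once
Reagents that add atoms: none
Why: Neutral Dess–Martin oxidation gives the α-alkoxy aldehyde without epimerising C8.

Step 16
Reactants: 23 α-alkoxy aldehyde
Product: 24 methyl (3R,4S)-3-hydroxy-4-[(4-methoxybenzyl)oxy]-2-methylidene-4-[(2R,3S)-4-methylidene-2-[(1Z)-2-methylhexa-1,5-dien-1-yl]-5-oxooxolan-3-yl]butanoate
Conditions: methyl acrylate (10 equiv), 3-hydroxyquinuclidine (0.5 equiv), neat, rt
Reagents that add atoms: methyl acrylate, C=CC(=O)OC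
Why: Morita–Baylis–Hillman reaction of the activated α-alkoxy aldehyde; the C9 centre is set by Felkin–Anh addition anti to the α-OPMB substituent, and the α-methylene lactone adds the amine only reversibly because it has no α-hydrogen to turn over.

Step 17
Reactants: 24 diene
Product: 25 macrocyclic core: methyl (1(10)E,4Z)-9-hydroxy-8-[(4-methoxybenzyl)oxy]-12-oxo-germacra-1(10),4,11(13)-trien-12,6-olid-14-oate with the C6–C9 configuration of 40
Conditions: Grubbs II catalyst (2 × 10 mol%), toluene (1 mM), 80 °C, slow addition, argon sparge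
Reagents that add atoms: none
Why: Ring-closing metathesis with loss of ethylene joins the C1 vinyl group to the 2-substituted acrylate; the medium ring and the trans-fused lactone allow only the ring-cis (1(10)E) olefin, the lactone methylene cannot compete because its closure would give a bridgehead olefin, and no stereocentre is formed.

Step 18
Reactants: 26 (R)-4-benzyl-3-propionyloxazolidin-2-one
Product: 28 (R)-4-benzyl-3-[(2R,3S)-3-hydroxy-2-methylbutanoyl]oxazolidin-2-one, via boron enolate 27 (not isolated)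
Conditions: Bu2BOTf, i-Pr2NEt, CH2Cl2, −78 to 0 °C; MeCHO, −78 to 0 °C; H2O2, MeOH, pH 7 buffer
Reagents that add atoms: acetaldehyde, CC=O
Why: Evans syn aldol, in which the Z boron enolate reacts through a Zimmerman–Traxler chair and the (R)-auxiliary shields one enolate face, setting both centres as (2R,3S).

Step 19
Reactants: 28 aldol adduct
Product: 29 (R)-4-benzyl-3-[(2R,3S)-2-methyl-3-(triethylsilyloxy)butanoyl]oxazolidin-2-one
Conditions: TESCl, imidazole, DMF, 0 °C
Reagents that add atoms: chlorotriethylsilane, CC[Si](Cl)(CC)CC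
Why: Silylation of the secondary alcohol blocks retro-aldol and self-acylation in the later esterification.

Step 20
Reactants: 29 silylated imide
Product: 30 (2R,3S)-2-methyl-3-(triethylsilyloxy)butanoic acid
Conditions: LiOH, H2O2, THF/H2O, 0 °C; Na2SO3; mild acid work-up
Reagents that add atoms: hydrogen peroxide, OO
Why: Hydroperoxide attacks the exocyclic imide carbonyl selectively and releases the acid without epimerising the α-centre.

Step 21
Reactants: 25 macrocyclic 9-alcohol; 30 acid
Product: 32 9-O-[(2R,3S)-2-methyl-3-(triethylsilyloxy)butanoyl] derivative of 25 (8-OPMB retained), via mixed anhydride 31 (not isolated)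
Conditions: 30, 2,4,6-trichlorobenzoyl chloride, Et3N, THF, rt; then 25, DMAP, toluene, rt
Reagents that add atoms: none
Why: Yamaguchi esterification acylates the hindered allylic C9 hydroxyl through the mixed anhydride and the acylpyridinium ion, with retention at C9 and no epimerisation of the acid.

Step 22
Reactants: 32 C9 ester PMB ether
Product: 33 8-hydroxy compound (9-ester retained, free 8-OH)
Conditions: DDQ, CH2Cl2/pH 7 buffer (10:1), 0 °C
Reagents that add atoms: none
Why: Oxidative cleavage of the PMB ether by DDQ at neutral pH should spare the TES ether, the olefins and both ester groups.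

Step 23
Reactants: 34 angelic acid [(Z)-2-methylbut-2-enoic acid]
Product: 35 (Z)-2-methylbut-2-en-1-ol
Conditions: LiAlH4, Et2O, 0 °C
Reagents that add atoms: none
Why: Hydride reduction of the acid to the allylic alcohol is a 1,2-reduction that keeps the Z geometry.

Step 24
Reactants: 35 (Z)-2-methylbut-2-en-1-ol
Product: 36 [(2R,3S)-2,3-dimethyloxiran-2-yl]methanol
Conditions: Ti(OiPr)4 (10 mol%), D-(−)-diethyl tartrate (12 mol%), t-BuOOH, 4 Å MS, CH2Cl2, −20 °C
Reagents that add atoms: tert-butyl hydroperoxide, CC(C)(C)OO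
Why: Sharpless asymmetric epoxidation; the D-(−)-tartrate catalyst should give the (2R,3S)-epoxy alcohol, which sets both epoxide centres of the epoxyangelate.

Step 25
Reactants: 36 epoxy alcohol
Product: 37 (2S,3S)-2,3-dimethyloxirane-2-carboxylic acid
Conditions: RuCl3 (cat.), NaIO4, CCl4/MeCN/H2O, rt
Reagents that add atoms: water, O
Why: Catalytic ruthenium tetroxide oxidises the primary alcohol through the aldehyde hydrate to the acid without opening the epoxide; the change of the C2 descriptor is formal.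

Step 26
Reactants: 33 8-hydroxy compound; 37 epoxy acid
Product: 39 TES-protected target (8-O-epoxyangelate, 9-O-silyloxy ester), via mixed anhydride 38 (not isolated)
Conditions: 37, 2,4,6-trichlorobenzoyl chloride, Et3N, THF, rt; then 33, DMAP, toluene, rt to 40 °C
Reagents that add atoms: none
Why: Yamaguchi esterification couples the α,α-disubstituted epoxy acid to the hindered C8 hydroxyl with retention, and the aprotic, short conditions should limit acyl migration and translactonisation.

Step 27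
Reactants: 39 TES-protected target
Product: 40 CNP0135583.1 (target)
Conditions: HF·pyridine, pyridine, THF, 0 °C
Reagents that add atoms: none
Why: Buffered fluoride removes the secondary TES ether under conditions mild enough for the epoxide, the α-methylene lactone and the three esters.

**Compound list**

1 | (E)-but-2-ene-1,4-diol | OC/C=C/CO | starting material
2 | (E)-4-[(4-methoxybenzyl)oxy]but-2-en-1-ol | OC/C=C/COCc1ccc(OC)cc1 | intermediate
3 | [(2R,3R)-3-{[(4-methoxybenzyl)oxy]methyl}oxiran-2-yl]methanol | OC[C@H]1O[C@@H]1COCc2ccc(OC)cc2 | intermediate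
4 | (2S,3S)-3-{[(4-methoxybenzyl)oxy]methyl}-5-(trimethylsilyl)pent-4-yne-1,2-diol | OC[C@@H](O)[C@@H](C#C[Si](C)(C)C)COCc1ccc(OC)cc1 | intermediate
5 | (2S,3S)-3-{[(4-methoxybenzyl)oxy]methyl}pent-4-yne-1,2-diol | OC[C@@H](O)[C@@H](C#C)COCc1ccc(OC)cc1 | intermediate
6 | (2S,3S)-1-[(tert-butyldimethylsilyl)oxy]-3-{[(4-methoxybenzyl)oxy]methyl}pent-4-yn-2-ol | CC(C)(C)[Si](C)(C)OC[C@@H](O)[C@@H](C#C)COCc1ccc(OC)cc1 | intermediate
7 | tert-butyl{[(2S,4S,5S)-5-ethynyl-2-(4-methoxyphenyl)-1,3-dioxan-4-yl]methoxy}dimethylsilane | CC(C)(C)[Si](C)(C)OC[C@H]1O[C@@H](c2ccc(OC)cc2)OC[C@@H]1C#C | intermediate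
8 | alkenylalane: diisobutylaluminium analogue of 9 (Al(i-Bu)2 in place of Bpin) | CC(C)(C)[Si](C)(C)OC[C@H]1O[C@@H](c2ccc(OC)cc2)OC[C@@H]1C(=C)[Al](CC(C)C)CC(C)C | intermediate
9 | tert-butyl{[(2S,4S,5S)-2-(4-methoxyphenyl)-5-[1-(4,4,5,5-tetramethyl-1,3,2-dioxaborolan-2-yl)ethenyl]-1,3-dioxan-4-yl]methoxy}dimethylsilane | CC(C)(C)[Si](C)(C)OC[C@H]1O[C@@H](c2ccc(OC)cc2)OC[C@@H]1C(=C)B3OC(C)(C)C(C)(C)O3 | intermediate
10 | (2S,3S)-4-[(tert-butyldimethylsilyl)oxy]-3-[(4-methoxybenzyl)oxy]-2-[1-(4,4,5,5-tetramethyl-1,3,2-dioxaborolan-2-yl)ethenyl]butan-1-ol | CC(C)(C)[Si](C)(C)OC[C@@H](OCc1ccc(OC)cc1)[C@@H](C(=C)B2OC(C)(C)C(C)(C)O2)CO | intermediate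
11 | (2R,3S)-4-[(tert-butyldimethylsilyl)oxy]-3-[(4-methoxybenzyl)oxy]-2-[1-(4,4,5,5-tetramethyl-1,3,2-dioxaborolan-2-yl)ethenyl]butanal | CC(C)(C)[Si](C)(C)OC[C@@H](OCc1ccc(OC)cc1)[C@@H](C(=C)B2OC(C)(C)C(C)(C)O2)C=O | intermediate
12 | but-3-en-1-ylmagnesium bromide | C=CCC[Mg]Br | starting material
13 | but-3-en-1-ylcopper(I) | C=CCC[Cu] | intermediate
14 | [(1Z)-2-methylhexa-1,5-dien-1-yl]copper(I) | C=CCC/C(C)=C\[Cu] | intermediate
15 | (1Z)-1-iodo-2-methylhexa-1,5-diene | C=CCC/C(C)=C\I | intermediate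
16 | [(1Z)-2-methylhexa-1,5-dien-1-yl]chromium(III) dichloride | C=CCC/C(C)=C\[Cr](Cl)Cl | intermediate
17 | (2S,3S,4R,5Z)-1-[(tert-butyldimethylsilyl)oxy]-2-[(4-methoxybenzyl)oxy]-6-methyl-3-[1-(4,4,5,5-tetramethyl-1,3,2-dioxaborolan-2-yl)ethenyl]deca-5,9-dien-4-ol | CC(C)(C)[Si](C)(C)OC[C@@H](OCc1ccc(OC)cc1)[C@@H](C(=C)B2OC(C)(C)C(C)(C)O2)[C@H](O)/C=C(/C)CCC=C | intermediate
18 | (2S,3S,4R,5Z)-1-[(tert-butyldimethylsilyl)oxy]-2-[(4-methoxybenzyl)oxy]-6-methyl-3-[1-(4,4,5,5-tetramethyl-1,3,2-dioxaborolan-2-yl)ethenyl]deca-5,9-dien-4-yl acetate | CC(C)(C)[Si](C)(C)OC[C@@H](OCc1ccc(OC)cc1)[C@@H](C(=C)B2OC(C)(C)C(C)(C)O2)[C@H](OC(C)=O)/C=C(/C)CCC=C | intermediate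
19 | potassium tert-butoxy(alkenyl)borate of 18 (ate complex at boron) | CC(C)(C)[Si](C)(C)OC[C@@H](OCc1ccc(OC)cc1)[C@@H](C(=C)[B-]2(OC(C)(C)C)OC(C)(C)C(C)(C)O2)[C@H](OC(C)=O)/C=C(/C)CCC=C.[K+] | intermediate
20 | potassium (3S,4R,5Z)-4-acetoxy-3-[(1S)-2-[(tert-butyldimethylsilyl)oxy]-1-[(4-methoxybenzyl)oxy]ethyl]-6-methyl-2-methylidenedeca-5,9-dienoate | CC(C)(C)[Si](C)(C)OC[C@@H](OCc1ccc(OC)cc1)[C@@H](C(=C)C(=O)[O-])[C@H](OC(C)=O)/C=C(/C)CCC=C.[K+] | intermediate
21 | (4S,5R)-4-[(1S)-2-[(tert-butyldimethylsilyl)oxy]-1-[(4-methoxybenzyl)oxy]ethyl]-3-methylidene-5-[(1Z)-2-methylhexa-1,5-dien-1-yl]oxolan-2-one | C=C1C(=O)O[C@H](/C=C(/C)CCC=C)[C@H]1[C@H](OCc2ccc(OC)cc2)CO[Si](C)(C)C(C)(C)C | intermediate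
22 | (4S,5R)-4-[(1S)-2-hydroxy-1-[(4-methoxybenzyl)oxy]ethyl]-3-methylidene-5-[(1Z)-2-methylhexa-1,5-dien-1-yl]oxolan-2-one | C=C1C(=O)O[C@H](/C=C(/C)CCC=C)[C@H]1[C@H](OCc2ccc(OC)cc2)CO | intermediate
23 | (2S)-2-[(4-methoxybenzyl)oxy]-2-[(2R,3S)-4-methylidene-2-[(1Z)-2-methylhexa-1,5-dien-1-yl]-5-oxooxolan-3-yl]acetaldehyde | C=C1C(=O)O[C@H](/C=C(/C)CCC=C)[C@H]1[C@H](OCc2ccc(OC)cc2)C=O | intermediate
24 | methyl (3R,4S)-3-hydroxy-4-[(4-methoxybenzyl)oxy]-2-methylidene-4-[(2R,3S)-4-methylidene-2-[(1Z)-2-methylhexa-1,5-dien-1-yl]-5-oxooxolan-3-yl]butanoate | C=C1C(=O)O[C@H](/C=C(/C)CCC=C)[C@H]1[C@H](OCc2ccc(OC)cc2)[C@H](O)C(=C)C(=O)OC | intermediate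
25 | methyl (1(10)E,4Z)-9-hydroxy-8-[(4-methoxybenzyl)oxy]-12-oxo-germacra-1(10),4,11(13)-trien-12,6-olid-14-oate, C6–C9 configured as in 40 | C=C1C(=O)O[C@@H]2/C=C(/C)CC/C=C(/C(=O)OC)[C@@H](O)[C@@H](OCc3ccc(OC)cc3)[C@@H]12 | intermediate
26 | (R)-4-benzyl-3-propionyloxazolidin-2-one | CCC(=O)N1[C@H](Cc2ccccc2)COC1=O | starting material
27 | (Z)-dibutylboron enolate of 26 | C/C=C(\OB(CCCC)CCCC)N1[C@H](Cc2ccccc2)COC1=O | intermediate
28 | (R)-4-benzyl-3-[(2R,3S)-3-hydroxy-2-methylbutanoyl]oxazolidin-2-one | O=C(N1[C@H](Cc2ccccc2)COC1=O)[C@H](C)[C@H](C)O | intermediate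
29 | (R)-4-benzyl-3-[(2R,3S)-2-methyl-3-(triethylsilyloxy)butanoyl]oxazolidin-2-one | O=C(N1[C@H](Cc2ccccc2)COC1=O)[C@H](C)[C@H](C)O[Si](CC)(CC)CC | intermediate
30 | (2R,3S)-2-methyl-3-(triethylsilyloxy)butanoic acid | OC(=O)[C@H](C)[C@H](C)O[Si](CC)(CC)CC | intermediate
31 | (2R,3S)-2-methyl-3-(triethylsilyloxy)butanoic 2,4,6-trichlorobenzoic anhydride | O=C(OC(=O)c1c(Cl)cc(Cl)cc1Cl)[C@H](C)[C@H](C)O[Si](CC)(CC)CC | intermediate
32 | 9-O-[(2R,3S)-2-methyl-3-(triethylsilyloxy)butanoyl] derivative of 25 (8-OPMB) | C=C1C(=O)O[C@@H]2/C=C(/C)CC/C=C(/C(=O)OC)[C@@H](OC(=O)[C@H](C)[C@H](C)O[Si](CC)(CC)CC)[C@@H](OCc3ccc(OC)cc3)[C@@H]12 | intermediate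
33 | 8-hydroxy compound: 32 with free 8-OH in place of 8-OPMB | C=C1C(=O)O[C@@H]2/C=C(/C)CC/C=C(/C(=O)OC)[C@@H](OC(=O)[C@H](C)[C@H](C)O[Si](CC)(CC)CC)[C@@H](O)[C@@H]12 | intermediate
34 | angelic acid, (Z)-2-methylbut-2-enoic acid | C/C=C(/C)C(=O)O | starting material
35 | (Z)-2-methylbut-2-en-1-ol | C/C=C(/C)CO | intermediate
36 | [(2R,3S)-2,3-dimethyloxiran-2-yl]methanol | OC[C@@]1(C)O[C@H]1C | intermediate
37 | (2S,3S)-2,3-dimethyloxirane-2-carboxylic acid | OC(=O)[C@@]1(C)O[C@H]1C | intermediate
38 | (2S,3S)-2,3-dimethyloxirane-2-carboxylic 2,4,6-trichlorobenzoic anhydride | O=C(OC(=O)c1c(Cl)cc(Cl)cc1Cl)[C@@]2(C)O[C@H]2C | intermediate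
39 | TES-protected target: 40 with a triethylsilyl ether on the side-chain hydroxyl | C=C1C(=O)O[C@@H]2/C=C(/C)CC/C=C(/C(=O)OC)[C@@H](OC(=O)[C@H](C)[C@H](C)O[Si](CC)(CC)CC)[C@@H](OC(=O)[C@@]3(C)O[C@H]3C)[C@@H]12 | intermediate
40 | CNP0135583.1: methyl (1(10)E,4Z,6R,7S,8S,9R)-8-{[(2S,3S)-2,3-dimethyloxiran-2-yl]carbonyloxy}-9-{[(2R,3S)-3-hydroxy-2-methylbutanoyl]oxy}-12-oxo-germacra-1(10),4,11(13)-trien-12,6-olid-14-oate | C=C1C(=O)O[C@@H]2/C=C(/C)CC/C=C(/C(=O)OC)[C@@H](OC(=O)[C@H](C)[C@H](C)O)[C@@H](OC(=O)[C@@]3(C)O[C@H]3C)[C@@H]12 | target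

**Step count and risks**

Total step count: 27. Longest linear sequence: 20 steps (steps 1–9, 11–17, 21, 22, 26, 27).

Steps most likely to fail:

Step 13 (proposed Cu/Pd relay). The two catalytic cycles may not mesh: the alkenylcopper may be protonated before it inserts CO2, the alkenyl group may pass from boron to palladium, or the π-allylpalladium may lose a β-hydride to a triene before the carboxylate is in place. The fallback uses known chemistry and takes the ring oxygen from the C6 hydroxyl instead. It sets out from alcohol 17: NHC–copper-catalysed carboxylation of its alkenylboronate with CO2 ([(IPr)CuCl], KOtBu 2.1 equiv, CO2 1 atm, THF, 65 °C, mild acid work-up) should give (3S,4R,5Z)-3-[(1S)-2-[(tert-butyldimethylsilyl)oxy]-1-[(4-methoxybenzyl)oxy]ethyl]-4-hydroxy-6-methyl-2-methylidenedeca-5,9-dienoic acid F1. This γ-hydroxy acid should lactonise on standing or with CSA (cat.) in CH2Cl2, and the route is rejoined at lactone 21.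

Step 17 (ring-closing metathesis). Closure onto the hindered, electron-poor 2-substituted acrylate may be slow, so that cross-metathesis oligomers build up, and ruthenium hydrides may isomerise the free allylic alcohol to a β-keto ester. The fallback changes the order of events so that the ring is closed last on a substrate without a free hydroxyl. It sets out from 24: esterification with acid 30 (DIC, DMAP cat., CH2Cl2, 0 °C) should give the 3-O-[(2R,3S)-2-methyl-3-(triethylsilyloxy)butanoyl] ester of 24 F2. Ring-closing metathesis of this diene ester (chelated second-generation ruthenium catalyst, toluene, 80 °C, high dilution) should then give 32 directly, where the route is rejoined.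

Step 16 (Morita–Baylis–Hillman reaction). Addition to the hindered α-alkoxy aldehyde may be slow, so that enolisation erodes the C8 centre and facial selectivity at C9 is poor. The fallback is a tandem Michael–aldol sequence that sets out from aldehyde 23. The lithium enolate formed from PhSeLi and methyl acrylate (THF, −78 °C) should add to 23 with Felkin selectivity to give methyl (3R,4S)-3-hydroxy-4-[(4-methoxybenzyl)oxy]-4-[(2R,3S)-4-methylidene-2-[(1Z)-2-methylhexa-1,5-dien-1-yl]-5-oxooxolan-3-yl]-2-[(phenylselanyl)methyl]butanoate F3 (mixture at C2). Oxidation (H2O2, pyridine, CH2Cl2, 0 °C) and selenoxide syn-elimination should then give 24, where the route is rejoined.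

Further compounds
F1 | step 13 | (3S,4R,5Z)-3-[(1S)-2-[(tert-butyldimethylsilyl)oxy]-1-[(4-methoxybenzyl)oxy]ethyl]-4-hydroxy-6-methyl-2-methylidenedeca-5,9-dienoic acid | CC(C)(C)[Si](C)(C)OC[C@@H](OCc1ccc(OC)cc1)[C@@H](C(=C)C(=O)O)[C@H](O)/C=C(/C)CCC=C
F2 | step 17 | 3-O-[(2R,3S)-2-methyl-3-(triethylsilyloxy)butanoyl] ester of 24 | C=C1C(=O)O[C@H](/C=C(/C)CCC=C)[C@H]1[C@H](OCc2ccc(OC)cc2)[C@H](OC(=O)[C@H](C)[C@H](C)O[Si](CC)(CC)CC)C(=C)C(=O)OC
F3 | step 16 | methyl (3R,4S)-3-hydroxy-4-[(4-methoxybenzyl)oxy]-4-[(2R,3S)-4-methylidene-2-[(1Z)-2-methylhexa-1,5-dien-1-yl]-5-oxooxolan-3-yl]-2-[(phenylselanyl)methyl]butanoate | C=C1C(=O)O[C@H](/C=C(/C)CCC=C)[C@H]1[C@H](OCc2ccc(OC)cc2)[C@H](O)C(C[Se]c3ccccc3)C(=O)OC
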